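J, the further reagent, stands at 0.18 M in the winter, spring and summer runs, while Z changes.

| flask | X | Z | J | remark | time |
|---|---|---|---|---|---|
| winter | 0.15 M | 0.16 M | 0.18 M | run made earlier |  |
| spring | 0.15 M | 0.29 M | 0.18 M | run made earlier |  |
| summer | 0.15 M | 0.65 M | 0.18 M | run made earlier |  |
| Tuesday's | 0.15 M | 0.180 M | 0.180 M |  | 4.0 min |
| Sunday's | 0.15 M | 0.540 M | 0.180 M |  | 4.0 min |

| run | time / min | X / % | G / % | D / % |
|---|---|---|---|---|
| winter | 0.333 | 76.3 | 8.7 | 14.5 |
| winter | 1.00 | 75.8 | 10.3 | 13.9 |
| winter | 2.00 | 75.8 | 10.2 | 14.6 |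
| winter | 3.00 | 76.0 | 10.0 | 14.2 |
| winter | 4.00 | 75.4 | 9.7 | 14.6 |
| spring | 0.833 | 89.4 | 4.8 | 4.8 |
| spring | 1.50 | 90.8 | 4.0 | 5.1 |
| spring | 2.50 | 90.2 | 5.4 | 5.0 |
| spring | 3.00 | 90.8 | 5.3 | 5.7 |
| spring | 4.00 | 89.8 | 5.1 | 6.0 |
| summer | 0.333 | 96.1 | 2.4 | 1.4 |
| summer | 1.00 | 96.2 | 1.0 | 3.1 |
| summer | 2.00 | 95.9 | 1.5 | 2.0 |
| summer | 3.00 | 96.1 | 1.8 | 1.5 |
| summer | 4.00 | 95.6 | 1.2 | 1.0 |

(each reading ± 0.5 percentage points)

* which of these there is most of at the end, counted by the X in it, Tuesday's (X / G / D)
* which of these there is most of at the end, counted by the X in it, Sunday's (X / G / D)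
* amount of the one of these that there is most of at the end, in percent of the X charged, Tuesday's
* amount of the one of these that there is most of at the end, in percent of the X charged, Sunday's



In the winter run X reads 76.3% at 0.333 min and 75.4% at 4.00 min, so we read that run as finished. But X is far from gone, and summer, with more Z, keeps more X at its last reading, 95.6% against 75.4%. So we suppose that X and Z compete for J and that the reaction ends with J. The J charged is then the X used plus the Z used.

The winter mean of X is 75.9%, which puts Z at 0.0162 M. That gives the selectivity factor s, the ln of the fraction of X left over the ln of the fraction of Z left, as 0.121.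

Now we solve each flask at its own end. In Tuesday's flask Z equals J, so the Z left equals the X used. Putting winter's X in as a first guess, s returns 82.4%, then 79.3%, then 80.9%. The passes swing, so we join the last two at their middle, 80.1%.

In Sunday's flask Z is charged in excess of J. Starting with X untouched, the passes give 95.2%, then 95.5%. By this reckoning X then holds more than D and G together in Tuesday's flask and in Sunday's flask.

The forecast names X for Tuesday's and X for Sunday's, with 80.2% (78.5% to 82%) and 95.4% (94.4% to 96.2%). Its ground: “The plateau then marks J exhausted.” Our own figures, 80.1% and 95.5%, are not the forecast's.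

Tuesday's flask ends with X 80.0%, D 11.5% and G 8.51%; Sunday's ends with X 95.3%, D 2.44% and G 2.24%.

    X + J → D (k = 0.501 /M/s)
    J + Z → E (k = 4.03 /M/s)
    D + E ⇌ G (K = 5.41 /M, k = 0.563 /M/s)

Here E is a further species formed on the way. Tuesday's X and Z at the end give s as 0.124. The neighbouring flask is Tuesday's with J cut to 0.045 M. There our s gives 96.6%, then 97.0%. That flask ends with X 96.9%, J 0% of its charge and Z 78% of its charge.

All runs are calculated for an exercise, noise included.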